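The route builds, rather than substitutes, the central benzene ring C3a'–C4'–C5'–C6'–C7'–C7a' of the upper dihydrobenzofuran. That ring is a 1,2,3,5-tetrasubstituted resorcinol. C3' sits on C3a' between the two oxygens, and C3 of the lower dihydrobenzofuran sits on C6', meta to both. A Danheiser benzannulation exploits exactly this pattern. In one thermal operation it forms three C–C bonds, closes the arene and joins the two stereodiads. Its precursors are a cyclobutenone attached through its C3 to C3 of the complete lower ring system, and a triisopropylsiloxyalkyne carrying C3' and a silylated C2' carbinol. All phenol protection is fluoride- or mild-acid-labile, so no Lewis-acid dealkylation follows.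

Key step: step 22

Locants and abbreviations: unprimed locants refer to the lower dihydrobenzofuran and primed locants to the upper one. MOM = methoxymethyl, TIPS = triisopropylsilyl, TES = triethylsilyl, TBS = tert-butyldimethylsilyl.

Assumption: Rh2(S-PTTL)4 is taken to deliver the 2R series in step 8, by analogy with related 2-aryl-2,3-dihydrobenzofuran-3-carboxylates. If the sense is opposite, the R-configured catalyst is used and nothing else changes.

Design remarks:
- **Siloxyalkyne source.** It is made by oxidising an acetylide, not by homologating an ester. The amide and alkyllithium bases of an ester homologation would enolise an α-aryl-β-silyloxy ester, with loss of C3' or elimination.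
- **Lower half.** It carries TIPS ethers. They survive zinc with an acid chloride, where acetals would not. They also offer no C–H bond placed for a competing carbene insertion.
- **Upper half.** It carries small MOM ethers, which keep the alkyne accessible.
- **No boron halides at the end.** They would ionise both O–C2-type bonds while the phenols are tied up as borates.
- **Ring closure.** The two oxygens on the new ring flank C3a' symmetrically, so either one may close the upper ring.

Step 1
Reactants: 1 4-bromo-2,6-dimethoxybenzaldehyde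
Product: 2 4-bromo-2,6-dihydroxybenzaldehyde
Conditions: AlCl3 (4 equiv), CH2Cl2, 0 °C to reflux; then 1 M HCl
Reagents that add atoms: none
Why: Chelation-assisted Lewis-acid ether cleavage works here because both methoxy groups lie ortho to the formyl group, so aluminium binds carbonyl and ether oxygen together and chloride removes each methyl group.

Step 2
Reactants: 3 4-hydroxybenzaldehyde
Product: 5 [4-(triisopropylsilyloxy)phenyl]methanol, via silylated aldehyde 4 (not isolated)
Conditions: TIPSCl, imidazole, CH2Cl2, rt; then MeOH, NaBH4, 0 °C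
Reagents that add atoms: triisopropylsilyl chloride, CC(C)[Si](Cl)(C(C)C)C(C)C
Why: Phenol silylation followed by borohydride reduction of the aldehyde are two routine operations that can be telescoped because 4 needs no purification.

Step 3
Reactants: 2 4-bromo-2,6-dihydroxybenzaldehyde; 5 [4-(triisopropylsilyloxy)phenyl]methanol
Product: 6 4-bromo-2-hydroxy-6-{[4-(triisopropylsilyloxy)phenyl]methoxy}benzaldehyde
Conditions: PPh3, DIAD, THF, 0 °C to rt (2 in slight excess)
Reagents that add atoms: none
Why: Mitsunobu etherification of an acidic phenol should stop after one alkylation because the remaining hydroxyl is locked in a hydrogen bond to the formyl group and is far less reactive.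

Step 4
Reactants: 6 4-bromo-2-hydroxy-6-{[4-(triisopropylsilyloxy)phenyl]methoxy}benzaldehyde
Product: 7 4-bromo-2-(triisopropylsilyloxy)-6-{[4-(triisopropylsilyloxy)phenyl]methoxy}benzaldehyde
Conditions: TIPSOTf, 2,6-lutidine, CH2Cl2, 0 °C
Reagents that add atoms: triisopropylsilyl triflate, CC(C)[Si](OS(=O)(=O)C(F)(F)F)(C(C)C)C(C)C
Why: Silylation with the reactive silyl triflate overcomes the hydrogen-bonded hindered phenol and installs a group that has no C–H bond placed for five-membered-ring carbene insertion later.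

Step 5
Reactants: 7 4-bromo-2-(triisopropylsilyloxy)-6-{[4-(triisopropylsilyloxy)phenyl]methoxy}benzaldehyde
Product: 8 5-bromo-2-(2-methoxyethenyl)-1-(triisopropylsilyloxy)-3-{[4-(triisopropylsilyloxy)phenyl]methoxy}benzene (E/Z mixture)
Conditions: MeOCH2PPh3Cl, NaN(SiMe3)2, THF, 0 °C; then 7, 0 °C to rt
Reagents that add atoms: (methoxymethyl)triphenylphosphonium chloride, COC[P+](c1ccccc1)(c1ccccc1)c1ccccc1.[Cl-]
Why: Wittig methoxymethylenation with a small non-stabilised ylide tolerates the two ortho substituents, and the alkene geometry is irrelevant to the next step.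

Step 6
Reactants: 8 the enol ether from step 5
Product: 9 methyl 2-[4-bromo-2-(triisopropylsilyloxy)-6-{[4-(triisopropylsilyloxy)phenyl]methoxy}phenyl]acetate
Conditions: C5H5NH[CrO3Cl] (pyridinium chlorochromate), 4 Å sieves, CH2Cl2, rt
Reagents that add atoms: pyridinium chlorochromate, [O-][Cr](=O)(=O)Cl.c1cc[nH+]cc1
Why: Chlorochromate oxidation of an enol ether, which adds oxygen at the alkoxy-bearing carbon with a 1,2-hydride shift, gives the methyl ester directly and so completes a two-step aldehyde-to-arylacetate homologation under non-basic conditions.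

Step 7
Reactants: 9 the methyl arylacetate from step 6
Product: 10 methyl 2-diazo-2-[4-bromo-2-(triisopropylsilyloxy)-6-{[4-(triisopropylsilyloxy)phenyl]methoxy}phenyl]acetate
Conditions: 4-acetamidobenzenesulfonyl azide, DBU, MeCN, 0 °C to rt
Reagents that add atoms: 4-acetamidobenzenesulfonyl azide, CC(=O)Nc1ccc(cc1)S(=O)(=O)N=[N+]=[N-]
Why: Regitz diazo transfer to the benzylic ester enolate is the standard entry to aryldiazoacetates, and anhydrous DBU leaves aryl TIPS ethers intact.

Step 8
Reactants: 10 the aryldiazoacetate from step 7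
Product: 11 methyl (2R,3S)-6-bromo-4-(triisopropylsilyloxy)-2-[4-(triisopropylsilyloxy)phenyl]-2,3-dihydro-1-benzofuran-3-carboxylate (cis)
Conditions: Rh2(S-PTTL)4 (dirhodium tetrakis[N-phthaloyl-(S)-tert-leucinate], 1 mol %), toluene, −60 °C
Reagents that add atoms: none
Why: Intramolecular C–H insertion of a donor/acceptor rhodium carbene into the activated benzylic ether C–H bond closes the five-membered ring, the chiral carboxylate pocket selects one enantiotopic hydrogen and so sets C2 as R, and the concerted insertion gives the cis ester, so that C3 is provisional.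

Step 9
Reactants: 11 the cis ester from step 8
Product: 12 methyl (2R,3R)-6-bromo-4-(triisopropylsilyloxy)-2-[4-(triisopropylsilyloxy)phenyl]-2,3-dihydro-1-benzofuran-3-carboxylate (trans)
Conditions: NaOMe (0.3 equiv), MeOH–THF, rt
Reagents that add atoms: none
Why: Base-mediated epimerisation through the ester enolate moves C3 to the more stable trans arrangement dictated by the untouched C2 centre, while ring opening by β-elimination is disfavoured because the C2–O1 bond lies near the nodal plane of the enolate.

Step 10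
Reactants: 12 the trans ester from step 9
Product: 14 (2R,3R)-6-bromo-3-ethynyl-4-(triisopropylsilyloxy)-2-[4-(triisopropylsilyloxy)phenyl]-2,3-dihydro-1-benzofuran, via trans aldehyde 13 (not isolated)
Conditions: i-Bu2AlH (1.1 equiv), CH2Cl2, −78 °C; MeOH; then K2CO3, dimethyl (1-diazo-2-oxopropyl)phosphonate, −78 °C to rt
Reagents that add atoms: dimethyl (1-diazo-2-oxopropyl)phosphonate, COP(=O)(OC)C(=[N+]=[N-])C(C)=O
Why: Partial hydride reduction followed in the same flask by Ohira–Bestmann (Seyferth–Gilbert) homologation is an established ester-to-alkyne telescope that avoids the organolithium reagents the aryl bromide would not tolerate, and any enolisation of 13 returns the favoured trans isomer.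

Step 11
Reactants: 14 the 3-ethynyl dihydrobenzofuran from step 10; 15 trichloroacetyl chloride
Product: 17 4,4-dichloro-3-[(2R,3S)-6-bromo-4-(triisopropylsilyloxy)-2-[4-(triisopropylsilyloxy)phenyl]-2,3-dihydro-1-benzofuran-3-yl]cyclobut-2-en-1-one (same spatial arrangement as 14), via dichloroketene 16 (not isolated)
Conditions: Zn(Cu) couple, 15 added slowly, Et2O–DME, rt
Reagents that add atoms: none
Why: In this ketene–alkyne (2+2) cycloaddition the terminal alkyne carbon attacks the carbonyl carbon of the electrophilic ketene, so the substituent ends at C3 of the cyclobutenone, and aryl bromide, silyl ethers and stereocentres are inert to zinc in ether.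

Step 12
Reactants: 17 the dichlorocyclobutenone from step 11
Product: 18 3-[(2R,3R)-6-bromo-4-(triisopropylsilyloxy)-2-[4-(triisopropylsilyloxy)phenyl]-2,3-dihydro-1-benzofuran-3-yl]cyclobut-2-en-1-one
Conditions: Zn dust, TMEDA, AcOH, EtOH, 0 °C to rt
Reagents that add atoms: none
Why: Buffered zinc reduction removes both α-chlorine atoms through zinc enolates without reducing or isomerising the strained enone, which is the standard second stage of the dichloroketene route to 3-substituted cyclobutenones.

Step 13
Reactants: 19 3,5-dihydroxyphenylacetic acid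
Product: 21 2-[3,5-bis(methoxymethoxy)phenyl]acetic acid, via methoxymethyl ester 20 (not isolated)
Conditions: MOMCl (3.5 equiv), i-Pr2NEt, CH2Cl2, 0 °C to rt; then LiOH, THF–H2O, rt; 1 M HCl to pH 4, 0 °C
Reagents that add atoms: chloromethyl methyl ether, COCCl; lithium hydroxide, [Li+].[OH-]
Why: Exhaustive acetal alkylation followed by saponification of the labile acyloxy acetal frees only the carboxyl group, since aryl MOM ethers are inert to hydroxide.

Step 14
Reactants: 21 2-[3,5-bis(methoxymethoxy)phenyl]acetic acid; 22 (S)-4-benzyl-1,3-oxazolidin-2-one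
Product: 24 (4S)-4-benzyl-3-{2-[3,5-bis(methoxymethoxy)phenyl]acetyl}-1,3-oxazolidin-2-one, via mixed pivalic anhydride 23 (not isolated)
Conditions: t-BuCOCl, Et3N, THF, −20 °C; then LiCl, 22, −20 °C to rt
Reagents that add atoms: pivaloyl chloride, CC(C)(C)C(=O)Cl (stays only in 23)
Why: N-acylation of the oxazolidinone through a mixed anhydride activated by LiCl needs no strong base, and attack occurs at the less hindered arylacetyl carbonyl.

Step 15
Reactants: 25 2,4-dihydroxybenzaldehyde
Product: 26 2,4-bis(methoxymethoxy)benzaldehyde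
Conditions: NaH, MOMCl, DMF, 0 °C to rt
Reagents that add atoms: chloromethyl methyl ether, COCCl
Why: Williamson-type acetal alkylation of both phenoxides, with a strong base so that the hydrogen-bonded 2-hydroxyl also reacts.

Step 16
Reactants: 24 the N-arylacetyl oxazolidinone from step 14; 26 2,4-bis(methoxymethoxy)benzaldehyde
Product: 29 (4S)-4-benzyl-3-{(2S,3S)-3-[2,4-bis(methoxymethoxy)phenyl]-2-[3,5-bis(methoxymethoxy)phenyl]-3-hydroxypropanoyl}-1,3-oxazolidin-2-one, via boron enolate 27 (not isolated), via boron aldolate 28 (not isolated)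
Conditions: Bu2BOTf, Et3N, CH2Cl2, −78 to 0 °C; 26, −78 to 0 °C; pH 7 buffer, MeOH, 30% H2O2, 0 °C
Reagents that add atoms: dibutylboron triflate, CCCCB(CCCC)OS(=O)(=O)C(F)(F)F (stays only in 27 and 28)
Why: In this Evans syn aldol the Z boron enolate reacts through a Zimmerman–Traxler chair on the face away from the benzyl group of the (S)-auxiliary, which sets C3' in the sense the target needs, while the C2' configuration formed alongside is provisional.

Step 17
Reactants: 29 the syn aldol from step 16
Product: 30 the triethylsilyl ether of 29, (2S,3S) in the acyl chain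
Conditions: TESCl, imidazole, DMAP (cat.), DMF, rt
Reagents that add atoms: triethylsilyl chloride, CC[Si](Cl)(CC)CC
Why: Silylation with the chloride and imidazole avoids silyl triflates, which could attack the MOM acetals, and is too mild for retro-aldol cleavage.

Step 18
Reactants: 30 the silylated aldol from step 17
Product: 31 (2R,3S)-3-[2,4-bis(methoxymethoxy)phenyl]-2-[3,5-bis(methoxymethoxy)phenyl]-3-(triethylsilyloxy)propan-1-ol
Conditions: LiBH4, MeOH (1 equiv), Et2O–THF, 0 °C
Reagents that add atoms: none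
Why: Reductive removal of the oxazolidinone with LiBH4 attacks the exocyclic imide carbonyl and is non-basic enough to leave the α-aryl centre untouched.

Step 19
Reactants: 31 the primary alcohol from step 18
Product: 32 (2S,3S)-3-[2,4-bis(methoxymethoxy)phenyl]-2-[3,5-bis(methoxymethoxy)phenyl]-3-(triethylsilyloxy)propanal
Conditions: Dess–Martin periodinane, NaHCO3, CH2Cl2, 0 °C to rt; used at once
Reagents that add atoms: none
Why: Buffered Dess–Martin oxidation gives the aldehyde under nearly neutral conditions, the gentlest choice for an enolisable α-aryl aldehyde.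

Step 20
Reactants: 32 the α-aryl aldehyde from step 19
Product: 33 (3S,4S)-1,1-dibromo-4-[2,4-bis(methoxymethoxy)phenyl]-3-[3,5-bis(methoxymethoxy)phenyl]-4-(triethylsilyloxy)but-1-ene
Conditions: CBr4, PPh3, CH2Cl2, 0 °C (ylide pre-formed); 2,6-lutidine, then 32, −20 to 0 °C
Reagents that add atoms: carbon tetrabromide, BrC(Br)(Br)Br
Why: Ramirez olefination, the first stage of the Corey–Fuchs sequence, runs without strong base at low temperature and therefore spares the C3' stereocentre next to the formyl group.

Step 21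
Reactants: 33 the dibromoalkene from step 20
Product: 36 (3R,4S)-4-[2,4-bis(methoxymethoxy)phenyl]-3-[3,5-bis(methoxymethoxy)phenyl]-4-(triethylsilyloxy)-1-(triisopropylsilyloxy)but-1-yne, via lithium acetylide 34 (not isolated), via lithium ynolate 35 (not isolated)
Conditions: n-BuLi (2.1 equiv), THF, −78 °C; t-BuOOLi (from t-BuOOH and LiN(SiMe3)2, THF, −78 °C), −78 to 0 °C; TIPSOTf, −78 to 0 °C
Reagents that add atoms: tert-butyl hydroperoxide, CC(C)(C)OO; triisopropylsilyl triflate, CC(C)[Si](OS(=O)(=O)C(F)(F)F)(C(C)C)C(C)C; n-butyllithium, [Li]CCCC (lithium only in 34 and 35)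
Why: Bromine–lithium exchange with Fritsch–Buttenberg–Wiechell shift (second Corey–Fuchs stage) gives the acetylide, the known oxygen transfer from lithium tert-butyl peroxide turns it into the ynolate, the bulky silyl triflate traps it on oxygen, and the negative charge of the acetylide shields the C3' hydrogen from further deprotonation.

Step 22
Reactants: 18 the lower-unit cyclobutenone from step 12; 36 the siloxyalkyne from step 21
Product: 41 5-[(2R,3R)-6-bromo-4-(triisopropylsilyloxy)-2-[4-(triisopropylsilyloxy)phenyl]-2,3-dihydro-1-benzofuran-3-yl]-2-{(1R,2S)-2-[2,4-bis(methoxymethoxy)phenyl]-1-[3,5-bis(methoxymethoxy)phenyl]-2-(triethylsilyloxy)ethyl}-3-(triisopropylsilyloxy)phenol, via vinylketene 37 (not isolated), via vinylcyclobutenone 38 (not isolated), via dienylketene 39 (not isolated), via cyclohexadienone 40 (not isolated)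
Conditions: 36 (1.0 equiv), 18 (1.2 equiv), toluene (0.4 M), argon, sealed vessel, 80 °C then 110 °C
Reagents that add atoms: none
Why: Four-electron electrocyclic opening of 18 gives vinylketene 37, whose ketene C=C adds (2+2) to the electron-rich alkyne 36 to give 38, and four-electron opening to dienylketene 39, six-electron closure to 40 and tautomerisation then deliver phenol 41. This is a Danheiser benzannulation, the established union of cyclobutenones with siloxy- or alkoxyalkynes, applied here to larger partners within the known scope of alkynes branched at the propargylic carbon. The one ring formed, the central benzene C3a'–C7a', is closed by the disrotatory six-electron electrocyclisation that makes C7'–C7a', after C7a'–C3a' and C4'–C5' have been made in the cycloaddition. No lasting stereocentre is created, since the sp3 ring carbon of 38 and the CH2 of 40 vanish on aromatisation, and C2, C3, C2' and C3' are untouched because the medium is neutral and aprotic. The only selectivity required is the orientation of the ketene–alkyne cycloaddition: the oxygen lone pair makes the alkyne carbon bearing C3' nucleophilic, so it bonds to the ketene carbonyl carbon, which places C3' between the new hydroxyl and the silyl ether and C3 para to it. Reversible reclosure of unreacted 37 to 18 preserves the ketene source while the hindered alkyne reacts, and the small MOM and TES groups around the alkyne were chosen to help that encounter.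

Step 23
Reactants: 41 the resorcinol monosilyl ether from step 22; 42 4-(tert-butyldimethylsilyloxy)styrene
Product: 43 the (E)-stilbene in which the C6 bromine of 41 is replaced by (E)-2-[4-(tert-butyldimethylsilyloxy)phenyl]ethenyl
Conditions: Pd2(dba)3 (2.5 mol %), [HP(t-Bu)3]BF4 (10 mol %), Cy2NMe, dioxane, 75 °C
Reagents that add atoms: none
Why: In this Heck reaction, oxidative addition of the aryl bromide to zerovalent palladium bearing a bulky electron-rich phosphine, syn insertion of the styrene and syn β-hydride elimination give the E-stilbene at moderate temperature under basic conditions that leave silyl ethers, acetals and the free phenol alone.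

Step 24
Reactants: 43 the protected stilbene from step 23
Product: 44 the hexaol with free OH on the stilbene ring, C4, the C2 aryl group, C4', C7a' and C2' and with four MOM ethers retained (C2 R, C3 R, C3' R, C2' S)
Conditions: Bu4NF (8 equiv), AcOH (8 equiv), THF, 0 °C to rt, argon
Reagents that add atoms: none
Why: Fluoride-mediated desilylation removes all five silyl groups while the acetals stay, and it is buffered with acetic acid so that the liberated 4-hydroxyphenyl group does not trigger base-induced opening of the lower ring.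

Step 25
Reactants: 44 the hexaol from step 24
Product: 45 CNP0118407.2 (2R,3R,2'R,3'R; E)
Conditions: HCl (about 1 M) in MeOH–THF, 40 °C, argon
Reagents that add atoms: none
Why: Acid-catalysed acetal methanolysis frees the last four phenols and ionises the C2' carbinol to the 2,4-dioxygenated benzylic cation (SN1 cycloetherification), which either of the two equivalent flanking hydroxyls captures with the aryl group anti to the C3' aryl group, so that C3' (R) sets C2' as R in the reversible and therefore thermodynamically trans closure.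

Compound list
1 | 4-bromo-2,6-dimethoxybenzaldehyde | COc1cc(Br)cc(OC)c1C=O | starting material
2 | 4-bromo-2,6-dihydroxybenzaldehyde | Oc1cc(Br)cc(O)c1C=O | intermediate
3 | 4-hydroxybenzaldehyde | Oc1ccc(C=O)cc1 | starting material
4 | 4-(triisopropylsilyloxy)benzaldehyde | CC(C)[Si](C(C)C)(C(C)C)Oc1ccc(C=O)cc1 | intermediate
5 | [4-(triisopropylsilyloxy)phenyl]methanol | CC(C)[Si](C(C)C)(C(C)C)Oc1ccc(CO)cc1 | intermediate
6 | mono-benzylated hydroxyaldehyde | O=Cc1c(O)cc(Br)cc1OCc1ccc(O[Si](C(C)C)(C(C)C)C(C)C)cc1 | intermediate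
7 | fully protected aldehyde | O=Cc1c(O[Si](C(C)C)(C(C)C)C(C)C)cc(Br)cc1OCc1ccc(O[Si](C(C)C)(C(C)C)C(C)C)cc1 | intermediate
8 | methyl enol ether (E/Z) | COC=Cc1c(O[Si](C(C)C)(C(C)C)C(C)C)cc(Br)cc1OCc1ccc(O[Si](C(C)C)(C(C)C)C(C)C)cc1 | intermediate
9 | methyl arylacetate | COC(=O)Cc1c(O[Si](C(C)C)(C(C)C)C(C)C)cc(Br)cc1OCc1ccc(O[Si](C(C)C)(C(C)C)C(C)C)cc1 | intermediate
10 | methyl aryldiazoacetate | COC(=O)C(=[N+]=[N-])c1c(O[Si](C(C)C)(C(C)C)C(C)C)cc(Br)cc1OCc1ccc(O[Si](C(C)C)(C(C)C)C(C)C)cc1 | intermediate
11 | cis ester (2R,3S) | Brc1cc(O[Si](C(C)C)(C(C)C)C(C)C)c2c(c1)O[C@@H](c1ccc(O[Si](C(C)C)(C(C)C)C(C)C)cc1)[C@H]2C(=O)OC | intermediate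
12 | trans ester (2R,3R) | Brc1cc(O[Si](C(C)C)(C(C)C)C(C)C)c2c(c1)O[C@@H](c1ccc(O[Si](C(C)C)(C(C)C)C(C)C)cc1)[C@@H]2C(=O)OC | intermediate
13 | trans aldehyde (2R,3R) | Brc1cc(O[Si](C(C)C)(C(C)C)C(C)C)c2c(c1)O[C@@H](c1ccc(O[Si](C(C)C)(C(C)C)C(C)C)cc1)[C@@H]2C=O | intermediate
14 | trans 3-ethynyl dihydrobenzofuran (2R,3R) | Brc1cc(O[Si](C(C)C)(C(C)C)C(C)C)c2c(c1)O[C@@H](c1ccc(O[Si](C(C)C)(C(C)C)C(C)C)cc1)[C@@H]2C#C | intermediate
15 | trichloroacetyl chloride | O=C(Cl)C(Cl)(Cl)Cl | starting material
16 | dichloroketene | O=C=C(Cl)Cl | intermediate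
17 | 4,4-dichlorocyclobutenone on C3 | Brc1cc(O[Si](C(C)C)(C(C)C)C(C)C)c2c(c1)O[C@@H](c1ccc(O[Si](C(C)C)(C(C)C)C(C)C)cc1)[C@@H]2C1=CC(=O)C1(Cl)Cl | intermediate
18 | cyclobutenone on C3 (key-step precursor) | Brc1cc(O[Si](C(C)C)(C(C)C)C(C)C)c2c(c1)O[C@@H](c1ccc(O[Si](C(C)C)(C(C)C)C(C)C)cc1)[C@@H]2C1=CC(=O)C1 | intermediate
19 | 3,5-dihydroxyphenylacetic acid | OC(=O)Cc1cc(O)cc(O)c1 | starting material
20 | methoxymethyl 2-[3,5-bis(methoxymethoxy)phenyl]acetate | COCOC(=O)Cc1cc(OCOC)cc(OCOC)c1 | intermediate
21 | 2-[3,5-bis(methoxymethoxy)phenyl]acetic acid | OC(=O)Cc1cc(OCOC)cc(OCOC)c1 | intermediate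
22 | (S)-4-benzyl-1,3-oxazolidin-2-one | O=C1N[C@@H](Cc2ccccc2)CO1 | starting material
23 | mixed pivalic anhydride | CC(C)(C)C(=O)OC(=O)Cc1cc(OCOC)cc(OCOC)c1 | intermediate
24 | N-arylacetyl oxazolidinone | O=C(Cc1cc(OCOC)cc(OCOC)c1)N1C(=O)OC[C@@H]1Cc1ccccc1 | intermediate
25 | 2,4-dihydroxybenzaldehyde | Oc1ccc(C=O)c(O)c1 | starting material
26 | 2,4-bis(methoxymethoxy)benzaldehyde | COCOc1ccc(C=O)c(OCOC)c1 | intermediate
27 | Z dibutylboron enolate | CCCCB(CCCC)O/C(=C\c1cc(OCOC)cc(OCOC)c1)N1C(=O)OC[C@@H]1Cc1ccccc1 | intermediate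
28 | dibutylboron aldolate | CCCCB(CCCC)O[C@H](c1ccc(OCOC)cc1OCOC)[C@@H](C(=O)N1C(=O)OC[C@@H]1Cc1ccccc1)c1cc(OCOC)cc(OCOC)c1 | intermediate
29 | syn aldol (2S,3S) | O[C@H](c1ccc(OCOC)cc1OCOC)[C@@H](C(=O)N1C(=O)OC[C@@H]1Cc1ccccc1)c1cc(OCOC)cc(OCOC)c1 | intermediate
30 | TES ether of the aldol | CC[Si](CC)(CC)O[C@H](c1ccc(OCOC)cc1OCOC)[C@@H](C(=O)N1C(=O)OC[C@@H]1Cc1ccccc1)c1cc(OCOC)cc(OCOC)c1 | intermediate
31 | primary alcohol (2R,3S) | CC[Si](CC)(CC)O[C@H](c1ccc(OCOC)cc1OCOC)[C@@H](CO)c1cc(OCOC)cc(OCOC)c1 | intermediate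
32 | α-aryl aldehyde (2S,3S) | CC[Si](CC)(CC)O[C@H](c1ccc(OCOC)cc1OCOC)[C@@H](C=O)c1cc(OCOC)cc(OCOC)c1 | intermediate
33 | 1,1-dibromoalkene (3S,4S) | CC[Si](CC)(CC)O[C@H](c1ccc(OCOC)cc1OCOC)[C@@H](C=C(Br)Br)c1cc(OCOC)cc(OCOC)c1 | intermediate
34 | lithium acetylide | CC[Si](CC)(CC)O[C@H](c1ccc(OCOC)cc1OCOC)[C@@H](C#C[Li])c1cc(OCOC)cc(OCOC)c1 | intermediate
35 | lithium ynolate | CC[Si](CC)(CC)O[C@H](c1ccc(OCOC)cc1OCOC)[C@@H](C#CO[Li])c1cc(OCOC)cc(OCOC)c1 | intermediate
36 | triisopropylsiloxyalkyne (3R,4S) (key-step precursor) | CC[Si](CC)(CC)O[C@H](c1ccc(OCOC)cc1OCOC)[C@@H](C#CO[Si](C(C)C)(C(C)C)C(C)C)c1cc(OCOC)cc(OCOC)c1 | intermediate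
37 | vinylketene | Brc1cc(O[Si](C(C)C)(C(C)C)C(C)C)c2c(c1)O[C@@H](c1ccc(O[Si](C(C)C)(C(C)C)C(C)C)cc1)[C@@H]2C(=C)C=C=O | intermediate
38 | 4-vinylcyclobutenone (ring sp3 carbon unassigned) | Brc1cc(O[Si](C(C)C)(C(C)C)C(C)C)c2c(c1)O[C@@H](c1ccc(O[Si](C(C)C)(C(C)C)C(C)C)cc1)[C@@H]2C(=C)C1C(=O)C([C@H]([C@H](O[Si](CC)(CC)CC)c3ccc(OCOC)cc3OCOC)c3cc(OCOC)cc(OCOC)c3)=C1O[Si](C(C)C)(C(C)C)C(C)C | intermediate
39 | dienylketene | Brc1cc(O[Si](C(C)C)(C(C)C)C(C)C)c2c(c1)O[C@@H](c1ccc(O[Si](C(C)C)(C(C)C)C(C)C)cc1)[C@@H]2C(=C)C=C(O[Si](C(C)C)(C(C)C)C(C)C)C(=C=O)[C@H]([C@H](O[Si](CC)(CC)CC)c3ccc(OCOC)cc3OCOC)c3cc(OCOC)cc(OCOC)c3 | intermediate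
40 | 2,4-cyclohexadienone | Brc1cc(O[Si](C(C)C)(C(C)C)C(C)C)c2c(c1)O[C@@H](c1ccc(O[Si](C(C)C)(C(C)C)C(C)C)cc1)[C@@H]2C1=CC(O[Si](C(C)C)(C(C)C)C(C)C)=C([C@H]([C@H](O[Si](CC)(CC)CC)c3ccc(OCOC)cc3OCOC)c3cc(OCOC)cc(OCOC)c3)C(=O)C1 | intermediate
41 | resorcinol monosilyl ether (key-step product) | Brc1cc(O[Si](C(C)C)(C(C)C)C(C)C)c2c(c1)O[C@@H](c1ccc(O[Si](C(C)C)(C(C)C)C(C)C)cc1)[C@@H]2c1cc(O)c([C@H]([C@H](O[Si](CC)(CC)CC)c3ccc(OCOC)cc3OCOC)c3cc(OCOC)cc(OCOC)c3)c(O[Si](C(C)C)(C(C)C)C(C)C)c1 | intermediate
42 | 4-(tert-butyldimethylsilyloxy)styrene | C=Cc1ccc(O[Si](C)(C)C(C)(C)C)cc1 | starting material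
43 | protected (E)-stilbene | CC(C)(C)[Si](C)(C)Oc1ccc(/C=C/c2cc(O[Si](C(C)C)(C(C)C)C(C)C)c3c(c2)O[C@@H](c2ccc(O[Si](C(C)C)(C(C)C)C(C)C)cc2)[C@@H]3c2cc(O)c([C@H]([C@H](O[Si](CC)(CC)CC)c3ccc(OCOC)cc3OCOC)c3cc(OCOC)cc(OCOC)c3)c(O[Si](C(C)C)(C(C)C)C(C)C)c2)cc1 | intermediate
44 | tetra-MOM hexaol | Oc1ccc(/C=C/c2cc(O)c3c(c2)O[C@@H](c2ccc(O)cc2)[C@@H]3c2cc(O)c([C@H]([C@H](O)c3ccc(OCOC)cc3OCOC)c3cc(OCOC)cc(OCOC)c3)c(O)c2)cc1 | intermediate
45 | CNP0118407.2 | Oc1ccc(/C=C/c2cc(O)c3c(c2)O[C@@H](c2ccc(O)cc2)[C@@H]3c2cc(O)c3c(c2)O[C@@H](c2ccc(O)cc2O)[C@@H]3c2cc(O)cc(O)c2)cc1 | target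

Total step count: 25. Longest linear sequence: 15 steps (steps 1, 3–12 and 22–25).

Steps most likely to fail

1. **Step 22.** The bulky propargylic carbon may slow the capture of the vinylketene. Ketene dimerisation, acylation of the newly formed phenol, stalling before the second ring opening, or drift of the cyclobutenone double bond out of the ring (erasing C3) could then compete. Early thermal closure of the upper ring would be harmless, because it converges on the same target.
 - The fallback makes the same ketene at room temperature by a photochemical Wolff rearrangement, the second-generation form of the benzannulation. It sets out from 14.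
 - Markovnikov hydroxycarbonylation (Pd(OAc)2, 2-(diphenylphosphino)pyridine, cat. MeSO3H, CO, aqueous THF) gives the 2-substituted acrylic acid F1.
 - Oxalyl chloride with cat. DMF gives the acid chloride F2.
 - Excess diazomethane in ether at 0 °C gives the α-diazo enone F3.
 - Irradiation of F3 with 36 in CH2Cl2 (medium-pressure mercury lamp) releases 37. The cascade through 38–40 is finished by brief warming, and the route is rejoined at 41.

2. **Step 21.** Competing deprotonation at C3' could cause loss of configuration or elimination of silanolate. Oxygen transfer to the acetylide may be incomplete, or the ynolate may be silylated on carbon instead of oxygen.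
 - The fallback reaches the ynolate by iodonium umpolung instead of acetylide oxidation. It sets out from 33.
 - n-BuLi followed by water gives the terminal alkyne F4.
 - [Hydroxy(tosyloxy)iodo]benzene with a desiccant gives the alkynyl(phenyl)iodonium tosylate F5.
 - Catalytic CuOTf in MeCN collapses F5 to the alkynyl tosylate F6.
 - MeLi at −78 °C attacks sulfur and liberates 35, which is silylated as before, so the route is rejoined at 36.

3. **Step 8.** The two ortho substituents twist the aryl ring out of conjugation with the carbene. Facial selectivity may be poor, insertion may be sluggish at low temperature, and carbene dimerisation may intervene.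
 - The fallback gives up catalyst control and resolves instead. It sets out from 10.
 - Rh2(OAc)4 in CH2Cl2 at rt gives 11 together with its mirror image, the (2S,3R) cis ester F7.
 - NaOMe in MeOH–THF converts the pair into 12 and the (2S,3S) trans ester F8.
 - Preparative chromatography on a chiral stationary phase separates them, and the route is rejoined at 12.

Further compounds
F1 | step 22 | 2-(lower dihydrobenzofuran-3-yl)prop-2-enoic acid, configuration as in 14 | Brc1cc(O[Si](C(C)C)(C(C)C)C(C)C)c2c(c1)O[C@@H](c1ccc(O[Si](C(C)C)(C(C)C)C(C)C)cc1)[C@@H]2C(=C)C(=O)O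
F2 | step 22 | 2-(lower dihydrobenzofuran-3-yl)prop-2-enoyl chloride, configuration as in 14 | Brc1cc(O[Si](C(C)C)(C(C)C)C(C)C)c2c(c1)O[C@@H](c1ccc(O[Si](C(C)C)(C(C)C)C(C)C)cc1)[C@@H]2C(=C)C(=O)Cl
F3 | step 22 | 1-diazo-3-(lower dihydrobenzofuran-3-yl)but-3-en-2-one, configuration as in 14 | Brc1cc(O[Si](C(C)C)(C(C)C)C(C)C)c2c(c1)O[C@@H](c1ccc(O[Si](C(C)C)(C(C)C)C(C)C)cc1)[C@@H]2C(=C)C(=O)C=[N+]=[N-]
F4 | step 21 | terminal alkyne, configuration as in 36 | CC[Si](CC)(CC)O[C@H](c1ccc(OCOC)cc1OCOC)[C@@H](C#C)c1cc(OCOC)cc(OCOC)c1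
F5 | step 21 | alkynyl(phenyl)iodonium tosylate, configuration as in 36 | CC[Si](CC)(CC)O[C@H](c1ccc(OCOC)cc1OCOC)[C@@H](C#C[I+]c1ccccc1)c1cc(OCOC)cc(OCOC)c1.Cc1ccc(cc1)S(=O)(=O)[O-]
F6 | step 21 | alkynyl tosylate, configuration as in 36 | CC[Si](CC)(CC)O[C@H](c1ccc(OCOC)cc1OCOC)[C@@H](C#COS(=O)(=O)c1ccc(C)cc1)c1cc(OCOC)cc(OCOC)c1
F7 | step 8 | (2S,3R) cis ester, enantiomer of 11 | Brc1cc(O[Si](C(C)C)(C(C)C)C(C)C)c2c(c1)O[C@H](c1ccc(O[Si](C(C)C)(C(C)C)C(C)C)cc1)[C@@H]2C(=O)OC
F8 | step 8 | (2S,3S) trans ester, enantiomer of 12 | Brc1cc(O[Si](C(C)C)(C(C)C)C(C)C)c2c(c1)O[C@H](c1ccc(O[Si](C(C)C)(C(C)C)C(C)C)cc1)[C@H]2C(=O)OC
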